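Cuts, in retrosynthetic order: C4 and C8 go back from CH2 to lactone C=O. Then the C1–OH and C5–OH bonds are cut, then the benzylic C2–O3 and C6–O7 bonds, and last the central C1–C5 bond, which leaves two dihydroferulic acid units.
Enabling feature: C1 and C5 are the fusion carbons shared by ring A (C1-C2-O3-C4-C5) and ring B (C5-C6-O7-C8-C1) of a cis-3,7-dioxabicyclo[3.3.0]octane. In the 4,8-dione, C5 is a CH alpha to C4=O and C1 a CH alpha to C8=O, so each can be enolised and can bond to oxygen on one face only.
Forward order: oxidative enolate homocoupling joins C1–C5. Benzylic dehydrogenative lactonisation closes ring A, then ring B. Both carbinols are placed on the finished dilactone, the carbonyls are reduced to CH2, and the phenols are released.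
Stereochemistry: (S)-4-isopropyloxazolidin-2-one fixes C1 and C5. These place the aryl groups at C2 and C6 trans to the neighbouring carboxyl carbon (exo). Cis fusion enforces retention at C5 and C1 during hydroxylation.

Key step: step 6

Remark: the locants C1 to C8 of the bicyclic core are used for the corresponding atoms of every intermediate, open-chain ones included; the racemic oxaziridine is acceptable in step 6 because the substrate alone decides the face of attack.

Step 1
Reactants: 1 3-(4-hydroxy-3-methoxyphenyl)propanoic acid (dihydroferulic acid)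
Product: 2 3-(4-benzyloxy-3-methoxyphenyl)propanoic acid
Conditions: BnBr, KOH, EtOH/H2O, reflux; then aq. HCl
Reagents that add atoms: benzyl bromide, BrCc1ccccc1
Why: Williamson ether synthesis in which the phenoxide of the dianion is alkylated and any benzyl ester formed alongside is saponified again in the hot alkaline medium, so only the aryl benzyl ether survives and no stereocentre is involved.

Step 2
Reactants: 2 3-(4-benzyloxy-3-methoxyphenyl)propanoic acid; 3 (S)-4-isopropyl-1,3-oxazolidin-2-one
Product: 5 (S)-3-[3-(4-benzyloxy-3-methoxyphenyl)propanoyl]-4-isopropyl-1,3-oxazolidin-2-one, via mixed pivalic anhydride 4 (not isolated)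
Conditions: PivCl, Et3N, THF, −20 °C; then LiCl, 3, −20 °C to rt
Reagents that add atoms: none
Why: N-acylation of a chiral oxazolidinone through the mixed pivalic anhydride with LiCl/Et3N activation, attack at the unhindered acyl carbon of 4 being favoured over the tert-butyl-flanked one, and the only stereocentre comes from 3 and is not touched.

Step 3
Reactants: 5 (S)-3-[3-(4-benzyloxy-3-methoxyphenyl)propanoyl]-4-isopropyl-1,3-oxazolidin-2-one (two molecules)
Product: 7 (2R,3R)-2,3-bis(4-benzyloxy-3-methoxybenzyl)-1,4-bis[(S)-4-isopropyl-2-oxo-1,3-oxazolidin-3-yl]butane-1,4-dione, via Z-lithium enolate 6 (not isolated)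
Conditions: LiN(iPr)2, THF, −78 °C; then PhI(OAc)2 (0.5 equiv), −78 °C to rt
Reagents that add atoms: none
Why: Oxidative homocoupling of a chiral N-acyloxazolidinone lithium enolate, a reaction established for 3-arylpropanoyl imides, in which the chelated Z-enolate 6 is oxidised by the trivalent iodine reagent and both alpha-carbons bond on the face turned away from the isopropyl group, setting C1 and C5 as R,R, with minor diastereomers removed by chromatography or crystallisation.

Step 4
Reactants: 7 (2R,3R)-bis-imide
Product: 9 (2R,3R)-2,3-bis(4-benzyloxy-3-methoxybenzyl)succinic acid, via bis-peroxy acid 8 (not isolated)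
Conditions: LiOH, H2O2, THF/H2O, 0 °C; then aq. Na2SO3; then aq. HCl
Reagents that add atoms: hydrogen peroxide, OO
Why: Hydroperoxide cleavage of N-acyloxazolidinones, in which LiOOH attacks the exocyclic imide carbonyls selectively even in this hindered succinyl system, sulfite reduces the peroxy acid 8, and the weakly basic medium at 0 °C leaves the alpha-stereocentres C1 and C5 unchanged.

Step 5
Reactants: 9 (2R,3R)-2,3-bis(4-benzyloxy-3-methoxybenzyl)succinic acid
Product: 11 (1S,2S,5S,6S)-2,6-bis(4-benzyloxy-3-methoxyphenyl)-3,7-dioxabicyclo[3.3.0]octane-4,8-dione (cis-fused; both aryl groups exo), via monolactone acid 10 (not isolated)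
Conditions: DDQ (2.5 equiv), 1,2-dichloroethane, 4 Å molecular sieves, rt to 50 °C
Reagents that add atoms: none
Why: DDQ-mediated dehydrogenative benzylic lactonisation of a 4-arylbutanoic acid motif, in which hydride is abstracted para to the benzyloxy group, the C4 carboxyl captures the C2 cation in a five-membered closure that puts the aryl group trans to the C8 carboxyl on C1 (10), and repetition at C6 with the C8 carboxyl, held cis to the C5 side chain by the R,R configuration, closes ring B with the aryl group on the convex face.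

Step 6
Reactants: 11 (1S,2S,5S,6S)-2,6-bis(4-benzyloxy-3-methoxyphenyl)-3,7-dioxabicyclo[3.3.0]octane-4,8-dione
Product: 15 (1S,2R,5S,6R)-2,6-bis(4-benzyloxy-3-methoxyphenyl)-1,5-dihydroxy-3,7-dioxabicyclo[3.3.0]octane-4,8-dione, via potassium enolate 12 (not isolated), via 5-hydroxy alkoxide 13 (not isolated), via alkoxide enolate dianion 14 (not isolated)
Conditions: KN(SiMe3)2 (1.1 equiv), THF, −78 °C, 10 min; 2-(phenylsulfonyl)-3-phenyloxaziridine (1.3 equiv), −78 °C; second cycle KN(SiMe3)2 (1.5 equiv), then oxaziridine (1.5 equiv), −78 °C; AcOH, −78 °C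
Reagents that add atoms: 2-(phenylsulfonyl)-3-phenyloxaziridine, O=S(=O)(c1ccccc1)N1OC1c1ccccc1
Why: KN(SiMe3)2 removes H5, the fusion proton alpha to the C4 carbonyl, and carbon C5 of the planar enolate 12 attacks the oxaziridine oxygen in an SN2-type transfer, the hemiaminal collapsing to the sulfonimine and alkoxide 13, after which a second base and oxidant cycle repeats the event at C1 through dianion 14. The closest known reaction is the Davis alpha-hydroxylation of lactone enolates that carry a fully substituted alpha-carbon, run here twice in one flask, and no ring is closed. Stereocontrol rests on enolising one fusion carbon at a time: the other fusion carbon stays tetrahedral, so the new C5–O bond must form cis to C1–H, and the new C1–O bond cis to C5–O, because the alternative is a trans-fused pair of five-membered rings, and OH therefore takes the place of H with retention at both centres. The dienolate is avoided on purpose, since with both fusion carbons planar only the aryl groups at C2 and C6 would tell the faces apart and they would send the oxidant to the wrong one. The selectivity required is oxygen transfer ahead of E1cB loss of carboxylate O7 from C6 (or O3 from C2); that opening is the reverse of a 5-endo-trig closure, the C6–O7 bond lying near the nodal plane of the enolate, and the potassium counter-ion, −78 °C and an enolate lifetime of minutes hold it back further. In 14 the extra beta-substituent is an oxide and no leaving group, H2 and H6 are far too weakly acidic to be removed so C2 and C6 keep their configuration, and the cold AcOH quench protonates both alkoxides before retro-aldol cleavage of C1–C5 can begin.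

Step 7
Reactants: 15 (1S,2R,5S,6R)-1,5-dihydroxy dilactone
Product: 16 (1S,2R,5S,6R)-2,6-bis(4-benzyloxy-3-methoxyphenyl)-3,7-dioxabicyclo[3.3.0]octane-1,4,5,8-tetrol (bis-lactol, anomeric mixture at C4 and C8)
Conditions: iBu2AlH (6 equiv), CH2Cl2, −78 °C; then aq. KNaC4H4O6 (potassium sodium tartrate)
Reagents that add atoms: none
Why: Partial reduction of gamma-lactones to lactols with iBu2AlH, in which two equivalents are consumed by the tertiary hydroxyls and the tetrahedral aluminium hemiacetals persist at −78 °C so that reduction stops at the lactol level, C4 and C8 becoming an inconsequential anomeric mixture while C1, C2, C5 and C6 are unaffected.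

Step 8
Reactants: 16 bis-lactol
Product: 17 (1S,2R,5S,6R)-2,6-bis(4-benzyloxy-3-methoxyphenyl)-3,7-dioxabicyclo[3.3.0]octane-1,5-diol (O,O'-dibenzylprinsepiol)
Conditions: Et3SiH (10 equiv), BF3·OEt2 (4 equiv), CH2Cl2/MeCN, −78 to −30 °C; then aq. NaHCO3
Reagents that add atoms: none
Why: Ionic silane deoxygenation of lactols (Kursanov–Parnes type), known for furofuran bis-lactols and for unprotected glycosyl hemiketals, in which BF3 ionises the anomeric C–OH bonds to ring oxocarbenium ions that Et3SiH reduces to the C4 and C8 methylenes, while the electron-withdrawing tertiary C–OH next to C2 and C6 disfavours ionisation of the benzylic C–O bonds at low temperature, so no stereocentre changes.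

Step 9
Reactants: 17 O,O'-dibenzylprinsepiol
Product: 18 prinsepiol, (1S,2R,5S,6R)-2,6-bis(4-hydroxy-3-methoxyphenyl)-3,7-dioxabicyclo[3.3.0]octane-1,5-diol
Conditions: H2 (1 atm), 10% Pd/C, EtOAc/EtOH, rt, stopped after uptake of two equivalents of H2
Reagents that add atoms: none
Why: Catalytic hydrogenolysis of aryl benzyl ethers, which are cleaved much faster than the two ring benzylic C–O bonds flanked by fully substituted carbinol carbons, so controlled hydrogen uptake should deliver 18 with all four stereocentres intact.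

Compound list
1 | 3-(4-hydroxy-3-methoxyphenyl)propanoic acid | COc1cc(CCC(=O)O)ccc1O | starting material
2 | 3-(4-benzyloxy-3-methoxyphenyl)propanoic acid | COc1cc(CCC(=O)O)ccc1OCc1ccccc1 | intermediate
3 | (S)-4-isopropyl-1,3-oxazolidin-2-one | CC(C)[C@H]1COC(=O)N1 | starting material
4 | 3-(4-benzyloxy-3-methoxyphenyl)propanoic pivalic anhydride | COc1cc(CCC(=O)OC(=O)C(C)(C)C)ccc1OCc1ccccc1 | intermediate
5 | (S)-3-[3-(4-benzyloxy-3-methoxyphenyl)propanoyl]-4-isopropyl-1,3-oxazolidin-2-one | COc1cc(CCC(=O)N2[C@@H](C(C)C)COC2=O)ccc1OCc1ccccc1 | intermediate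
6 | Z-lithium enolate of 5 | COc1cc(C/C=C(\O[Li])N2[C@@H](C(C)C)COC2=O)ccc1OCc1ccccc1 | intermediate
7 | (2R,3R)-2,3-bis(4-benzyloxy-3-methoxybenzyl)-1,4-bis[(S)-4-isopropyl-2-oxo-1,3-oxazolidin-3-yl]butane-1,4-dione | O=C(N1[C@@H](C(C)C)COC1=O)[C@H](Cc1ccc(OCc2ccccc2)c(OC)c1)[C@@H](Cc1ccc(OCc2ccccc2)c(OC)c1)C(=O)N1[C@@H](C(C)C)COC1=O | intermediate
8 | (2R,3R)-2,3-bis(4-benzyloxy-3-methoxybenzyl)butanediperoxoic acid | OOC(=O)[C@H](Cc1ccc(OCc2ccccc2)c(OC)c1)[C@@H](Cc1ccc(OCc2ccccc2)c(OC)c1)C(=O)OO | intermediate
9 | (2R,3R)-2,3-bis(4-benzyloxy-3-methoxybenzyl)succinic acid | OC(=O)[C@H](Cc1ccc(OCc2ccccc2)c(OC)c1)[C@@H](Cc1ccc(OCc2ccccc2)c(OC)c1)C(=O)O | intermediate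
10 | (2S,3S,4R)-2-(4-benzyloxy-3-methoxyphenyl)-4-(4-benzyloxy-3-methoxybenzyl)-5-oxotetrahydrofuran-3-carboxylic acid (aryl trans to CO2H, CO2H cis to arylmethyl) | COc1cc([C@H]2OC(=O)[C@H](Cc3ccc(OCc4ccccc4)c(OC)c3)[C@@H]2C(=O)O)ccc1OCc1ccccc1 | intermediate
11 | (1S,2S,5S,6S)-2,6-bis(4-benzyloxy-3-methoxyphenyl)-3,7-dioxabicyclo[3.3.0]octane-4,8-dione | COc1cc([C@H]2OC(=O)[C@@H]3[C@@H](c4ccc(OCc5ccccc5)c(OC)c4)OC(=O)[C@H]23)ccc1OCc1ccccc1 | intermediate
12 | potassium C4=C5 enolate of 11 | COc1cc([C@H]2OC([O-])=C3[C@@H](c4ccc(OCc5ccccc5)c(OC)c4)OC(=O)[C@H]23)ccc1OCc1ccccc1.[K+] | intermediate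
13 | potassium alkoxide of the 5-hydroxy dilactone (oxygen cis to H1, other centres as in 11) | COc1cc([C@H]2OC(=O)[C@]3([O-])[C@@H](c4ccc(OCc5ccccc5)c(OC)c4)OC(=O)[C@H]23)ccc1OCc1ccccc1.[K+] | intermediate
14 | dipotassium 5-alkoxide C1=C8 enolate | COc1cc([C@H]2OC(=O)[C@]3([O-])[C@@H](c4ccc(OCc5ccccc5)c(OC)c4)OC([O-])=C23)ccc1OCc1ccccc1.[K+].[K+] | intermediate
15 | (1S,2R,5S,6R)-2,6-bis(4-benzyloxy-3-methoxyphenyl)-1,5-dihydroxy-3,7-dioxabicyclo[3.3.0]octane-4,8-dione | COc1cc([C@H]2OC(=O)[C@]3(O)[C@@H](c4ccc(OCc5ccccc5)c(OC)c4)OC(=O)[C@]23O)ccc1OCc1ccccc1 | intermediate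
16 | (1S,2R,5S,6R)-2,6-bis(4-benzyloxy-3-methoxyphenyl)-3,7-dioxabicyclo[3.3.0]octane-1,4,5,8-tetrol (C4 and C8 undefined) | COc1cc([C@H]2OC(O)[C@]3(O)[C@@H](c4ccc(OCc5ccccc5)c(OC)c4)OC(O)[C@]23O)ccc1OCc1ccccc1 | intermediate
17 | (1S,2R,5S,6R)-2,6-bis(4-benzyloxy-3-methoxyphenyl)-3,7-dioxabicyclo[3.3.0]octane-1,5-diol | COc1cc([C@H]2OC[C@]3(O)[C@@H](c4ccc(OCc5ccccc5)c(OC)c4)OC[C@]23O)ccc1OCc1ccccc1 | intermediate
18 | prinsepiol | COc1cc([C@H]2OC[C@]3(O)[C@@H](c4ccc(O)c(OC)c4)OC[C@]23O)ccc1O | target

Total step count: 9. Longest linear sequence: 9 steps (1 to 18).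

Steps most likely to fail

Step 6. Several things may go wrong:
- The fusion enolate may open by beta-elimination during its lifetime.
- Oxygen transfer may be sluggish because the bulky oxidant must approach next to the exo aryl group.
- The sulfonimine may consume the second charge of base.
- The alkoxide may undergo retro-aldol cleavage.

The fallback is a Rubottom oxidation, again at one fusion carbon at a time. Starting from 11, LiN(SiMe3)2 (one equivalent) is added to 11 premixed with Me3SiCl in THF at −95 °C. The enolate is then silylated as it forms, giving the C4=C5 trimethylsilyl ketene acetal F1. Dimethyldioxirane in acetone/CH2Cl2 at −40 °C, a small and neutral oxidant, epoxidises it cis to C1–H, and silyl migration gives the 5-trimethylsilyloxy dilactone F2. The same pair of operations at C1 leads through the C1=C8 trimethylsilyl ketene acetal F3 to the 1,5-bis(trimethylsilyloxy) dilactone F4. Aqueous citric acid in THF removes both silyl groups and the route is rejoined at 15.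

Step 5. Three things may go wrong:
- The benzylic cation may lose a proton towards C1 or C5, which would erase an auxiliary-derived stereocentre.
- The second arene may capture the first cation in Friedel–Crafts fashion.
- A benzyl ether may be lost by oxidation.

The fallback uses a neutral quinone methide instead of a cation. Starting from 9, hydrogenolysis (H2, Pd/C, EtOAc/MeOH; no ring C–O bond is present yet) gives (2R,3R)-2,3-bis(4-hydroxy-3-methoxybenzyl)succinic acid F5. Ag2O in CH2Cl2/acetone oxidises each 4-alkylguaiacol unit to its para-quinone methide. The gamma-carboxyl group adds to it at C2 and then C6, the closure that also operates in the oxidative dimerisation of ferulic acid, giving the bis-phenol dilactone F6. Mitsunobu benzylation (BnOH, PPh3, diisopropyl azodicarboxylate, THF), chosen because it avoids phenoxide formation, returns to 11.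

Step 8. Three things may go wrong:
- The Lewis acid may ionise the benzylic C2–O3 and C6–O7 bonds, leading to epimerisation or reductive ring opening.
- The alpha-hydroxy oxocarbenium ion may undergo a 1,2-shift.
- Deoxygenation may be incomplete.

The fallback opens both rings and recloses them by alkylation at C4 and C8, replacing steps 7 and 8. Starting from 15, LiAlH4 in THF at 0 °C gives the hexaol F7. TsCl in pyridine at 0 °C sulfonylates only the two primary hydroxyls to give the bis-tosylate F8. K2CO3 in MeOH then closes both tetrahydrofuran rings. Closure occurs either by direct 5-exo-tet displacement by the benzylic hydroxyl or by way of the bis-epoxide F9, which the same hydroxyl opens at its CH2 terminus (catalytic pyridinium p-toluenesulfonate if needed). Only the achiral carbons C4 and C8 undergo substitution, so C1, C2, C5 and C6 are untouched, and the route is rejoined at 17.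

Further compounds
F1 | step 6 | C4=C5 trimethylsilyl ketene acetal of 11 (C1, C2, C6 as in 11) | COc1cc([C@H]2OC(O[Si](C)(C)C)=C3[C@@H](c4ccc(OCc5ccccc5)c(OC)c4)OC(=O)[C@H]23)ccc1OCc1ccccc1
F2 | step 6 | 5-trimethylsilyloxy dilactone (silyloxy group cis to H1) | COc1cc([C@H]2OC(=O)[C@]3(O[Si](C)(C)C)[C@@H](c4ccc(OCc5ccccc5)c(OC)c4)OC(=O)[C@H]23)ccc1OCc1ccccc1
F3 | step 6 | C1=C8 trimethylsilyl ketene acetal of F2 | COc1cc([C@H]2OC(=O)[C@]3(O[Si](C)(C)C)[C@@H](c4ccc(OCc5ccccc5)c(OC)c4)OC(O[Si](C)(C)C)=C23)ccc1OCc1ccccc1
F4 | step 6 | 1,5-bis(trimethylsilyloxy) dilactone (bis-silyl ether of 15) | COc1cc([C@H]2OC(=O)[C@]3(O[Si](C)(C)C)[C@@H](c4ccc(OCc5ccccc5)c(OC)c4)OC(=O)[C@]23O[Si](C)(C)C)ccc1OCc1ccccc1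
F5 | step 5 | (2R,3R)-2,3-bis(4-hydroxy-3-methoxybenzyl)succinic acid | OC(=O)[C@H](Cc1ccc(O)c(OC)c1)[C@@H](Cc1ccc(O)c(OC)c1)C(=O)O
F6 | step 5 | (1S,2S,5S,6S)-2,6-bis(4-hydroxy-3-methoxyphenyl)-3,7-dioxabicyclo[3.3.0]octane-4,8-dione | COc1cc([C@H]2OC(=O)[C@@H]3[C@@H](c4ccc(O)c(OC)c4)OC(=O)[C@H]23)ccc1O
F7 | step 8 | (1R,2S,3S,4R)-1,4-bis(4-benzyloxy-3-methoxyphenyl)-2,3-bis(hydroxymethyl)butane-1,2,3,4-tetrol | COc1cc([C@@H](O)[C@@](O)(CO)[C@](O)(CO)[C@H](O)c2ccc(OCc3ccccc3)c(OC)c2)ccc1OCc1ccccc1
F8 | step 8 | bis(p-toluenesulfonate) of the two primary hydroxyls of F7 | COc1cc([C@@H](O)[C@@](O)(COS(=O)(=O)c2ccc(C)cc2)[C@](O)(COS(=O)(=O)c2ccc(C)cc2)[C@H](O)c2ccc(OCc3ccccc3)c(OC)c2)ccc1OCc1ccccc1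
F9 | step 8 | (2S,2'S)-2,2'-bis[(R)-(4-benzyloxy-3-methoxyphenyl)(hydroxy)methyl]-2,2'-bioxirane | COc1cc([C@@H](O)[C@@]2(CO2)[C@]2(CO2)[C@H](O)c2ccc(OCc3ccccc3)c(OC)c2)ccc1OCc1ccccc1
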